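Compare two times for each flask: how long the target lasts and how long the flask runs.

| flask | starting material | protic impurity | temperature | remark | time |
|---|---|---|---|---|---|
| Friday's | 0.64 M | 0.90 M | 75 °C | run made earlier |  |
| Monday's | 0.64 M | 1.4 M | 110 °C | run made earlier |  |
| Sunday's | 0.96 M | 0.64 M | 75 °C | run made earlier |  |
| alpha | 0.64 M | 0.640 M |  | at 80 °C until 8.0 min, from then on at 140 °C | 12 min |
| eta | 0.64 M | 0.640 M | 110 °C |  | 12 min |
| delta | 0.64 M | 0.640 M | 80 °C |  | 12 min |
| gamma | 0.64 M | 0.640 M | 140 °C |  | 12 min |

| run | time / min | target / % | over-reaction product / % |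
|---|---|---|---|
| Friday's | 6.00 | 26.5 | 3.2 |
| Friday's | 12.0 | 22.2 | 8.1 |
| Friday's | 15.0 | 20.3 | 10.6 |
| Friday's | 30.0 | 13.1 | 17.3 |
| Friday's | 50.0 | 7.6 | 21.4 |
| Friday's | 80.0 | 3.8 | 26.4 |
| Monday's | 1.00 | 17.1 | 20.1 |
| Monday's | 3.00 | 4.2 | 39.7 |
| Monday's | 5.00 | 0.9 | 44.8 |
| Monday's | 8.00 | 0.5 | 46.1 |
| Monday's | 12.0 | 0 | 47.2 |
| Monday's | 15.0 | 0 | 47.8 |
| Sunday's | 8.00 | 32.2 | 6.2 |
| Sunday's | 25.0 | 21.7 | 17.7 |
| Sunday's | 30.0 | 19.1 | 21.3 |
| Sunday's | 60.0 | 8.8 | 33.5 |
| Sunday's | 80.0 | 6.5 | 37.0 |

(readings scatter by 0.5 percentage points)

- percent here means starting material units held: one target or over-reaction product counts as two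

* the flask that comes out highest in share of target in all that became target or over-reaction product, or "all alike" when all lie within 1.5 percentage points (alpha / eta / delta / gamma / all alike)
* share of target in all that became target or over-reaction product, alpha
* share of target in all that became target or over-reaction product, eta
* share of target in all that became target or over-reaction product, delta
* share of target in all that became target or over-reaction product, gamma

Two chemists dispute these flasks. The first holds a clock view: the target appears in an early burst and then decays first order, so its share (the selectivity) is a survival. I side with this view and read the decay from the runs. Friday's target falls at 0.0284 min⁻¹ and Monday's at 0.702 min⁻¹, which gives an activation energy of 102 kJ mol⁻¹. At 80 °C the lifetime is then 21.4 min, so delta keeps 57.1% by my reckoning over the full 12 min. The reckoned target lifetime at 140 °C, 0.140 min, is one over the net first-order decay constant of the target, as read from the fall in these runs and extrapolated in temperature. It is far shorter than the 4.00 min of alpha's hot stretch.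

The second chemist holds a feed view: starting material goes on making target, and heat speeds the making along with the loss, so the share holds up. Sunday's sum of target and over-reaction product rises by 5.1 percentage points between 8.00 min and 80.0 min. Friday's reading at 12.0 min gives a share of 73.3%, and this chemist expects about that for delta.

The forecast takes the clock side and names delta: delta 63%, eta 0.6%, alpha 0.1%, gamma 0.1%. This stands above my delta. For eta it says “pure decay gives nothing, so only late feed survives”.

The simulation gives delta 60.3%, eta 0.601%, alpha 0.0137% and gamma 0%, with delta highest. Delta lies well below the feed chemist's figure, but that view keeps eta, whose share stands above the bare survival of 0.0220%. In gamma, half of the making of target up to 12 min is done by 0.0888 min and half of its loss by 0.181 min, beside the reckoned lifetime of 0.140 min. Both times are tiny against the 12 min run, and gamma ends with 0% target.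

    2 starting material ⇌ target (K = 0.563 M⁻¹, k = 0.00386 M⁻¹ s⁻¹, Ea = 76.0 kJ mol⁻¹, ΔH = 5.00 kJ mol⁻¹)
    starting material + protic impurity → quenched substrate (k = 4.58 × 10⁻⁴ M⁻¹ s⁻¹, Ea = 70.0 kJ mol⁻¹)
    target → over-reaction product (k = 8.11 × 10⁻⁴ s⁻¹, Ea = 114 kJ mol⁻¹)
    (constants at 80 °C)

The neighbour flask, gamma with 1.1 M of protic impurity, runs 85.7 reckoned lifetimes at 140 °C, so its burst of target should not survive. The computed share is 0%, with 69.0% over-reaction product.

The data were computed on assumed constants, noise included.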